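The dihydrobenzofuran is opened at its aryl–oxygen bond O1–C7a. In ring A, C7a lies between C7 (OMe) and C3a and para to the C5 side chain, so it is the phenolic carbon of a dihydroferulate. This phenol first steers iodine to C3a and then leaves as triflate. The key step, a palladium-catalysed intramolecular etherification, contracts a six-membered aryl(alkoxo)palladium chelate to the five-membered ring by expelling the metal. As no bond at C2 or C3 is touched, the (1R,2S) array of the acyclic precursor is copied into the trans-(2R,3S) ring. That precursor is a monosilylated 1,2-diarylpropane-1,3-diol made by transfer hydrogenation with dynamic kinetic resolution.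

Key step: step 8

Remark: atoms are numbered as in 2,3-dihydrobenzofuran (O1, C2, C3, C3a, C4 to C7, C7a). Ring A is the benzo ring and ring B is the aryl group on C2. The three starting materials are assumed to be commercial.

Step 1
Reactants: 1 methyl 3-(4-hydroxy-3-methoxyphenyl)propanoate (methyl dihydroferulate)
Product: 2 methyl 3-(4-hydroxy-3-iodo-5-methoxyphenyl)propanoate
Conditions: NIS (1.05 equiv), TsOH·H2O (10 mol %), MeCN, 0 °C to rt
Reagents that add atoms: N-iodosuccinimide, O=C1CCC(=O)N1I
Why: Electrophilic aromatic iodination: the free phenol is the dominant director, its para position carries the side chain and one ortho position the methoxy group, so iodine should enter at the only open ortho carbon, the future C3a.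

Step 2
Reactants: 2 methyl 3-(4-hydroxy-3-iodo-5-methoxyphenyl)propanoate
Product: 3 methyl 3-[3-iodo-5-methoxy-4-(trifluoromethylsulfonyloxy)phenyl]propanoate
Conditions: Tf2O, pyridine, CH2Cl2, 0 °C
Reagents that add atoms: triflic anhydride, O=S(=O)(OS(=O)(=O)C(F)(F)F)C(F)(F)F
Why: O-Sulfonylation of a phenol: the triflate makes the future C7a an electrophilic carbon and also masks the phenol, which would otherwise condense with the ketone introduced in step 4 to a benzofuran.

Step 3
Reactants: 4 1-(4-hydroxy-3-methoxyphenyl)ethanone (acetovanillone)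
Product: 5 1-[3-methoxy-4-(triisopropylsilyloxy)phenyl]ethanone
Conditions: TIPSCl, imidazole, DMF, rt
Reagents that add atoms: chlorotriisopropylsilane, CC(C)[Si](Cl)(C(C)C)C(C)C
Why: Silyl ether formation: the hindered triisopropylsilyl group should withstand the phosphate and carbonate bases, the formate medium and the hydride of the later steps, and it falls to fluoride at the end.

Step 4
Reactants: 3 methyl 3-[3-iodo-5-methoxy-4-(trifluoromethylsulfonyloxy)phenyl]propanoate; 5 1-[3-methoxy-4-(triisopropylsilyloxy)phenyl]ethanone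
Product: 6 methyl 3-[3-methoxy-5-[2-[3-methoxy-4-(triisopropylsilyloxy)phenyl]-2-oxoethyl]-4-(trifluoromethylsulfonyloxy)phenyl]propanoate
Conditions: Pd2(dba)3 (1.5 mol %), P(tBu)3·HBF4 (6 mol %), K3PO4, toluene, 70 °C
Reagents that add atoms: none
Why: Palladium-catalysed ketone α-arylation (Buchwald–Hartwig type): with the P(tBu)3 catalyst, oxidative addition at the carbon–iodine bond should be much faster than at the doubly ortho-flanked C–OTf bond, the mild phosphate base spares ester and triflate, and the bulk of the new aryl group should stop a second arylation.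

Step 5
Reactants: 6 methyl 3-[3-methoxy-5-[2-[3-methoxy-4-(triisopropylsilyloxy)phenyl]-2-oxoethyl]-4-(trifluoromethylsulfonyloxy)phenyl]propanoate
Product: 7 racemic methyl 3-[3-[3-hydroxy-1-[3-methoxy-4-(triisopropylsilyloxy)phenyl]-1-oxopropan-2-yl]-5-methoxy-4-(trifluoromethylsulfonyloxy)phenyl]propanoate
Conditions: (CH2O)n (1.1 equiv), K2CO3 (10 mol %), DMSO, rt
Reagents that add atoms: formaldehyde (from paraformaldehyde), C=O
Why: Base-catalysed crossed aldol addition (hydroxymethylation) of the acidic deoxybenzoin CH2 to formaldehyde; the new stereocentre (future C3) forms as a racemate and stays configurationally labile next to the ketone, which step 7 turns to advantage.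

Step 6
Reactants: 7 racemic methyl 3-[3-[3-hydroxy-1-[3-methoxy-4-(triisopropylsilyloxy)phenyl]-1-oxopropan-2-yl]-5-methoxy-4-(trifluoromethylsulfonyloxy)phenyl]propanoate
Product: 8 racemic methyl 3-[3-[3-(tert-butyldiphenylsilyloxy)-1-[3-methoxy-4-(triisopropylsilyloxy)phenyl]-1-oxopropan-2-yl]-5-methoxy-4-(trifluoromethylsulfonyloxy)phenyl]propanoate
Conditions: TBDPSCl, imidazole, CH2Cl2, 0 °C to rt
Reagents that add atoms: tert-butylchlorodiphenylsilane, CC(C)(C)[Si](Cl)(c1ccccc1)c1ccccc1
Why: Silylation of the primary alcohol: it removes the only competing oxygen nucleophile for step 8, blocks retro-aldol loss of formaldehyde, and the bulky, acid-stable tert-butyldiphenylsilyl group is little prone to oxygen-to-oxygen migration.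

Step 7
Reactants: 8 racemic methyl 3-[3-[3-(tert-butyldiphenylsilyloxy)-1-[3-methoxy-4-(triisopropylsilyloxy)phenyl]-1-oxopropan-2-yl]-5-methoxy-4-(trifluoromethylsulfonyloxy)phenyl]propanoate
Product: 9 methyl 3-[3-[(1R,2S)-3-(tert-butyldiphenylsilyloxy)-1-hydroxy-1-[3-methoxy-4-(triisopropylsilyloxy)phenyl]propan-2-yl]-5-methoxy-4-(trifluoromethylsulfonyloxy)phenyl]propanoate
Conditions: RuCl[(R,R)-TsDPEN](p-cymene) (2 mol %), HCO2H/Et3N (1:1), EtOAc, 40 °C
Reagents that add atoms: none
Why: Noyori–Ikariya asymmetric transfer hydrogenation with dynamic kinetic resolution: Et3N racemises the α-aryl ketone through its enol while the (R,R)-catalyst delivers hydride to one carbonyl face, which sets C1 (future C2) as R, and it reduces faster the epimer in which this face is also the Felkin–Anh face (aryl group anti to the incoming hydride), which sets C2 (future C3) as S.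

Step 8
Reactants: 9 methyl 3-[3-[(1R,2S)-3-(tert-butyldiphenylsilyloxy)-1-hydroxy-1-[3-methoxy-4-(triisopropylsilyloxy)phenyl]propan-2-yl]-5-methoxy-4-(trifluoromethylsulfonyloxy)phenyl]propanoate
Product: 10 methyl 3-[(2R,3S)-3-(tert-butyldiphenylsilyloxymethyl)-7-methoxy-2-[3-methoxy-4-(triisopropylsilyloxy)phenyl]-2,3-dihydro-1-benzofuran-5-yl]propanoate
Conditions: [Pd(allyl)Cl]2 (2.5 mol %), RockPhos (6 mol %), Cs2CO3 (1.5 equiv), 4 Å MS, toluene, 80 °C
Reagents that add atoms: none
Why: Oxidative addition of the C7a–OTf bond to the zerovalent palladium–RockPhos complex, binding of the C2 hydroxyl and its deprotonation by Cs2CO3 should give a six-membered aryl(alkoxo)palladium chelate (Pd, O1, C2, C3, C3a, C7a), and C–O reductive elimination then expels the metal and leaves the five-membered ring. The closest known reaction type is the Buchwald–Hartwig intramolecular etherification of 2-(2-haloaryl)ethanols that carry secondary alcohols, and aryl sulfonates are established electrophiles in palladium-catalysed C–O coupling. The single ring formed (O1–C2–C3–C3a–C7a) is closed by ipso substitution at C7a, formally a contraction of the palladacycle by loss of one atom. No stereocentre is created: the C2–O1, C2–C3 and C3–C3a bonds are spectators, so (1R,2S)-9 should map with retention onto trans-(2R,3S)-10, and the quinone-methide ionisation at C2 that a closure at the O1–C2 bond would risk is never opened. Reductive elimination must outrun β-hydride elimination of C2–H, which the very bulky di-tert-butyl biaryl phosphine and the chelate geometry favour; O1 must be the only nucleophile, which the silyl ether on the C3 hydroxymethyl group secures; and the triflate must escape cleavage at sulfur, for which the weak, insoluble carbonate base in dry toluene is chosen. The methyl ester and both silyl ethers should be inert under these conditions.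

Step 9
Reactants: 10 methyl 3-[(2R,3S)-3-(tert-butyldiphenylsilyloxymethyl)-7-methoxy-2-[3-methoxy-4-(triisopropylsilyloxy)phenyl]-2,3-dihydro-1-benzofuran-5-yl]propanoate
Product: 11 3-[(2R,3S)-3-(tert-butyldiphenylsilyloxymethyl)-7-methoxy-2-[3-methoxy-4-(triisopropylsilyloxy)phenyl]-2,3-dihydro-1-benzofuran-5-yl]propan-1-ol
Conditions: iBu2AlH (2.5 equiv), CH2Cl2, −78 to 0 °C; aqueous work-up
Reagents that add atoms: none
Why: Hydride reduction of an ester to the primary alcohol: the ester is the only reducible group left, and silyl ethers, aryl ethers and both stereocentres should be untouched at low temperature.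

Step 10
Reactants: 11 3-[(2R,3S)-3-(tert-butyldiphenylsilyloxymethyl)-7-methoxy-2-[3-methoxy-4-(triisopropylsilyloxy)phenyl]-2,3-dihydro-1-benzofuran-5-yl]propan-1-ol; 12 (E)-ferulic acid
Product: 13 3-[(2R,3S)-3-(tert-butyldiphenylsilyloxymethyl)-7-methoxy-2-[3-methoxy-4-(triisopropylsilyloxy)phenyl]-2,3-dihydro-1-benzofuran-5-yl]propyl (E)-3-(4-hydroxy-3-methoxyphenyl)prop-2-enoate
Conditions: 12 (1.5 equiv), PPh3, DIAD, THF, 0 °C to rt
Reagents that add atoms: none
Why: Mitsunobu esterification: only the carboxylic acid is acidic enough to protonate the betaine and to act as the nucleophile, so the free phenol of 12 needs no protection, the reacting carbon is a primary non-stereogenic CH2, and the E-alkene is not affected.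

Step 11
Reactants: 13 3-[(2R,3S)-3-(tert-butyldiphenylsilyloxymethyl)-7-methoxy-2-[3-methoxy-4-(triisopropylsilyloxy)phenyl]-2,3-dihydro-1-benzofuran-5-yl]propyl (E)-3-(4-hydroxy-3-methoxyphenyl)prop-2-enoate
Product: 14 3-[(2R,3S)-2-(4-hydroxy-3-methoxyphenyl)-3-(hydroxymethyl)-7-methoxy-2,3-dihydro-1-benzofuran-5-yl]propyl (E)-3-(4-hydroxy-3-methoxyphenyl)prop-2-enoate (CNP0149450.1)
Conditions: Bu4NF/AcOH (1:1, 3 equiv), THF, 0 °C to rt
Reagents that add atoms: none
Why: Fluoride-induced desilylation: both silyl ethers fall in one operation, and the acetic acid buffer keeps the liberated phenoxide protonated, so neither the cinnamate ester nor the benzylic C2–O1 bond (para-quinone-methide opening) should be attacked.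

Compound list
1 | methyl 3-(4-hydroxy-3-methoxyphenyl)propanoate | COC(=O)CCc1ccc(O)c(OC)c1 | starting material
2 | methyl 3-(4-hydroxy-3-iodo-5-methoxyphenyl)propanoate | Ic1cc(CCC(=O)OC)cc(OC)c1O | intermediate
3 | methyl 3-[3-iodo-5-methoxy-4-(trifluoromethylsulfonyloxy)phenyl]propanoate | Ic1cc(CCC(=O)OC)cc(OC)c1OS(=O)(=O)C(F)(F)F | intermediate
4 | 1-(4-hydroxy-3-methoxyphenyl)ethanone (acetovanillone) | CC(=O)c1ccc(O)c(OC)c1 | starting material
5 | 1-[3-methoxy-4-(triisopropylsilyloxy)phenyl]ethanone | CC(=O)c1ccc(O[Si](C(C)C)(C(C)C)C(C)C)c(OC)c1 | intermediate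
6 | methyl 3-[3-methoxy-5-[2-[3-methoxy-4-(triisopropylsilyloxy)phenyl]-2-oxoethyl]-4-(trifluoromethylsulfonyloxy)phenyl]propanoate | COC(=O)CCc1cc(OC)c(OS(=O)(=O)C(F)(F)F)c(CC(=O)c2ccc(O[Si](C(C)C)(C(C)C)C(C)C)c(OC)c2)c1 | intermediate
7 | racemic methyl 3-[3-[3-hydroxy-1-[3-methoxy-4-(triisopropylsilyloxy)phenyl]-1-oxopropan-2-yl]-5-methoxy-4-(trifluoromethylsulfonyloxy)phenyl]propanoate | COC(=O)CCc1cc(OC)c(OS(=O)(=O)C(F)(F)F)c(C(CO)C(=O)c2ccc(O[Si](C(C)C)(C(C)C)C(C)C)c(OC)c2)c1 | intermediate
8 | racemic methyl 3-[3-[3-(tert-butyldiphenylsilyloxy)-1-[3-methoxy-4-(triisopropylsilyloxy)phenyl]-1-oxopropan-2-yl]-5-methoxy-4-(trifluoromethylsulfonyloxy)phenyl]propanoate | COC(=O)CCc1cc(OC)c(OS(=O)(=O)C(F)(F)F)c(C(CO[Si](c2ccccc2)(c2ccccc2)C(C)(C)C)C(=O)c2ccc(O[Si](C(C)C)(C(C)C)C(C)C)c(OC)c2)c1 | intermediate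
9 | methyl 3-[3-[(1R,2S)-3-(tert-butyldiphenylsilyloxy)-1-hydroxy-1-[3-methoxy-4-(triisopropylsilyloxy)phenyl]propan-2-yl]-5-methoxy-4-(trifluoromethylsulfonyloxy)phenyl]propanoate | COC(=O)CCc1cc(OC)c(OS(=O)(=O)C(F)(F)F)c(c1)[C@@H](CO[Si](c1ccccc1)(c1ccccc1)C(C)(C)C)[C@H](c1ccc(O[Si](C(C)C)(C(C)C)C(C)C)c(OC)c1)O | intermediate
10 | methyl 3-[(2R,3S)-3-(tert-butyldiphenylsilyloxymethyl)-7-methoxy-2-[3-methoxy-4-(triisopropylsilyloxy)phenyl]-2,3-dihydro-1-benzofuran-5-yl]propanoate | COC(=O)CCc1cc(OC)c2c(c1)[C@@H](CO[Si](c1ccccc1)(c1ccccc1)C(C)(C)C)[C@H](c1ccc(O[Si](C(C)C)(C(C)C)C(C)C)c(OC)c1)O2 | intermediate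
11 | 3-[(2R,3S)-3-(tert-butyldiphenylsilyloxymethyl)-7-methoxy-2-[3-methoxy-4-(triisopropylsilyloxy)phenyl]-2,3-dihydro-1-benzofuran-5-yl]propan-1-ol | OCCCc1cc(OC)c2c(c1)[C@@H](CO[Si](c1ccccc1)(c1ccccc1)C(C)(C)C)[C@H](c1ccc(O[Si](C(C)C)(C(C)C)C(C)C)c(OC)c1)O2 | intermediate
12 | (E)-ferulic acid | COc1cc(/C=C/C(=O)O)ccc1O | starting material
13 | 3-[(2R,3S)-3-(tert-butyldiphenylsilyloxymethyl)-7-methoxy-2-[3-methoxy-4-(triisopropylsilyloxy)phenyl]-2,3-dihydro-1-benzofuran-5-yl]propyl (E)-3-(4-hydroxy-3-methoxyphenyl)prop-2-enoate | COc1cc(/C=C/C(=O)OCCCc2cc(OC)c3c(c2)[C@@H](CO[Si](c2ccccc2)(c2ccccc2)C(C)(C)C)[C@H](c2ccc(O[Si](C(C)C)(C(C)C)C(C)C)c(OC)c2)O3)ccc1O | intermediate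
14 | 3-[(2R,3S)-2-(4-hydroxy-3-methoxyphenyl)-3-(hydroxymethyl)-7-methoxy-2,3-dihydro-1-benzofuran-5-yl]propyl (E)-3-(4-hydroxy-3-methoxyphenyl)prop-2-enoate | COc1cc(/C=C/C(=O)OCCCc2cc(OC)c3c(c2)[C@@H](CO)[C@H](c2ccc(O)c(OC)c2)O3)ccc1O | target

Total step count: 11
Longest linear sequence: 10 steps (steps 1, 2 and 4 to 11, from 1 to 14)

Steps most likely to fail

1. Step 8 (key step).
- What may go wrong: β-hydride elimination of the alkoxopalladium intermediate, with oxidation at C2 and reductive loss of the triflate. Cleavage of the triflate at sulfur or slow C–O reductive elimination at the doubly ortho-substituted carbon are also possible.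
- Fallback, from 9 back to 10: the polarity at C7a is inverted and the same O1–C7a bond is made by an oxidative copper coupling.
- Miyaura borylation of 9 (PdCl2(dppf), B2pin2, KOAc, dioxane, 80 °C) would give the (1R,2S)-configured aryl pinacol boronate F1.
- A Chan–Evans–Lam etherification (Cu(OAc)2, DMAP, 4 Å MS, O2, CH2Cl2, rt) would then join the C2 hydroxyl to C7a with loss of boron and give 10. The bonds at C2 and C3 are again untouched.

2. Step 7.
- What may go wrong: racemisation of the ketone that is too slow relative to reduction, weak discrimination between the matched and the mismatched epimer, or β-elimination of the silyloxy group from the enol(ate).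
- Fallback, from 8 back to 9: the dynamic process is given up.
- Reduction of 8 under pure Felkin–Anh substrate control (LiBH(sBu)3, THF, −78 °C) would give the racemic syn alcohol. This is 9 together with its mirror image, the (1S,2R)-alcohol F2.
- An acylative kinetic resolution would follow (isobutyric anhydride, iPr2NEt, CHCl3, 0 °C). It would use the benzotetramisole enantiomer that acylates (1S)-carbinols faster, which is (S)-benzotetramisole by the accepted π-stacking model.
- This should convert F2 into the (1S,2R)-isobutyrate F3 and leave 9, which is separated by chromatography and enters step 8.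

3. Step 4.
- What may go wrong: a follow-up oxidative addition at the triflate with O-arylation of the product enolate (aromatisation to a benzofuran), double arylation, or hydrolysis of triflate or ester by the base at elevated temperature.
- Fallback, from 5 and 3 back to 6: the C3–C3a bond is made without any enolate.
- Ketone 5 would be converted through its enol phosphate (LDA, ClP(O)(OEt)2, then LDA, THF, −78 °C to rt) into the terminal alkyne 4-ethynyl-2-methoxy-1-(triisopropylsilyloxy)benzene F4.
- A Sonogashira coupling with 3 (PdCl2(PPh3)2, CuI, Et3N, THF, rt), selective for the carbon–iodine bond, would give the diarylalkyne F5.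
- Gold-catalysed hydration (Ph3PAuNTf2, H2O, dioxane, 60 °C) should place the carbonyl group on the alkyne carbon next to the donor-substituted ring B, which is 6.

Further compounds
F1 | step 8 | methyl 3-[3-[(1R,2S)-3-(tert-butyldiphenylsilyloxy)-1-hydroxy-1-[3-methoxy-4-(triisopropylsilyloxy)phenyl]propan-2-yl]-5-methoxy-4-(4,4,5,5-tetramethyl-1,3,2-dioxaborolan-2-yl)phenyl]propanoate | COC(=O)CCc1cc(OC)c(B2OC(C)(C)C(C)(C)O2)c(c1)[C@@H](CO[Si](c1ccccc1)(c1ccccc1)C(C)(C)C)[C@H](c1ccc(O[Si](C(C)C)(C(C)C)C(C)C)c(OC)c1)O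
F2 | step 7 | methyl 3-[3-[(1S,2R)-3-(tert-butyldiphenylsilyloxy)-1-hydroxy-1-[3-methoxy-4-(triisopropylsilyloxy)phenyl]propan-2-yl]-5-methoxy-4-(trifluoromethylsulfonyloxy)phenyl]propanoate | COC(=O)CCc1cc(OC)c(OS(=O)(=O)C(F)(F)F)c(c1)[C@H](CO[Si](c1ccccc1)(c1ccccc1)C(C)(C)C)[C@@H](c1ccc(O[Si](C(C)C)(C(C)C)C(C)C)c(OC)c1)O
F3 | step 7 | methyl 3-[3-[(1S,2R)-3-(tert-butyldiphenylsilyloxy)-1-(2-methylpropanoyloxy)-1-[3-methoxy-4-(triisopropylsilyloxy)phenyl]propan-2-yl]-5-methoxy-4-(trifluoromethylsulfonyloxy)phenyl]propanoate | COC(=O)CCc1cc(OC)c(OS(=O)(=O)C(F)(F)F)c(c1)[C@H](CO[Si](c1ccccc1)(c1ccccc1)C(C)(C)C)[C@@H](c1ccc(O[Si](C(C)C)(C(C)C)C(C)C)c(OC)c1)OC(=O)C(C)C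
F4 | step 4 | 4-ethynyl-2-methoxy-1-(triisopropylsilyloxy)benzene | C#Cc1ccc(O[Si](C(C)C)(C(C)C)C(C)C)c(OC)c1
F5 | step 4 | methyl 3-[3-methoxy-5-[2-[3-methoxy-4-(triisopropylsilyloxy)phenyl]ethynyl]-4-(trifluoromethylsulfonyloxy)phenyl]propanoate | COC(=O)CCc1cc(OC)c(OS(=O)(=O)C(F)(F)F)c(C#Cc2ccc(O[Si](C(C)C)(C(C)C)C(C)C)c(OC)c2)c1
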